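**Retrosynthetic overview**

- The strategy rests on the 1,3-relationship of the brominated ring carbons C2 and C4 of the N-methylpyrrole (across C3, with N1 bearing methyl). They are traced back to the lactam carbonyl C2 and the ketone carbonyl C4 of 1-methylpyrrolidine-2,4-dione 7, the keto form of a 2,4-dihydroxypyrrole.
- C3–Br and C5–Br are taken back to C–H (late electrophilic bromination of 9). C2–Br and C4–Br are taken back to C=O (two deoxybrominations, 9 from 8 from 7, the second with aromatisation).
- 7 comes from the 3-ethoxycarbonyl tetramic acid 5 by loss of the ester. 5 is cut at C3–C4 (Dieckmann/Claisen) to the acyclic malonamide diester 3. This is the only ring closure; the pyrrolidine ring formed here becomes the pyrrole.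
- 3 comes from sarcosine ethyl ester hydrochloride 1 and ethyl malonyl chloride 2 by amide formation (N1–C2).

Key step: step 2

Remark on the chemistry: sarcosine ethyl ester is taken as its commercial hydrochloride and freed in the flask by Et3N. The target has no stereocentre, so no stereocontrol is needed anywhere.

**Route**

Step 1
Reactants: 1 sarcosine ethyl ester hydrochloride; 2 ethyl malonyl chloride (ethyl 3-chloro-3-oxopropanoate)
Product: 3 ethyl N-(3-ethoxy-3-oxopropanoyl)-N-methylglycinate
Conditions: Et3N (2.2 equiv), CH2Cl2, 0 °C to rt, slow addition of 2
Reagents that add atoms: none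
Why: Schotten–Baumann-type N-acylation, in which the freed secondary amine attacks the acid chloride carbonyl (far more electrophilic than either ethyl ester) to give the tertiary amide, with slow addition at 0 °C holding back ketene formation from the malonyl chloride.

Step 2
Reactants: 3 ethyl N-(3-ethoxy-3-oxopropanoyl)-N-methylglycinate
Product: 5 ethyl 4-hydroxy-1-methyl-2-oxo-2,5-dihydro-1H-pyrrole-3-carboxylate, via sodium enolate 4 (not isolated)
Conditions: NaOEt (1.1 equiv), EtOH, reflux; then aq. HCl, 0 °C
Reagents that add atoms: none
Why: Ethoxide removes a proton from the malonyl methylene (flanked by the ester and amide carbonyls), and the stabilised carbanion adds to the glycinate ester carbonyl, the tetrahedral intermediate expelling ethoxide to form the C3–C4 bond; this is an intramolecular Claisen condensation of the Lacey–Dieckmann type, the standard entry to 3-alkoxycarbonyl tetramic acids. The pyrrolidine ring closes in the 5-exo-trig mode, the attacked C=O lying outside the forming ring. No stereocentre is created, since C3 ends up sp2 in the enol and C5 is a methylene. The selectivity needed is between the two possible Claisen directions: malonyl carbon onto the glycinate ester, or glycinate carbon onto the malonyl ester, which would give an isomeric five-membered ring with the ester at C5. It is secured by the large acidity gap, the malonyl CH2 being the only position enolised by NaOEt in EtOH. The product is a vinylogous acid that is deprotonated at once to sodium enolate 4, which takes it out of the equilibrium until the acid quench releases 5.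

Step 3
Reactants: 5 ethyl 4-hydroxy-1-methyl-2-oxo-2,5-dihydro-1H-pyrrole-3-carboxylate
Product: 7 1-methylpyrrolidine-2,4-dione, via carboxylic acid 6 (not isolated)
Conditions: MeCN, H2O (few equiv), reflux; concentrated cold and used at once
Reagents that add atoms: none
Why: Dealkoxycarbonylation of a 3-alkoxycarbonyl tetramic acid in wet boiling acetonitrile, in which the enolised β-keto ester is hydrolysed to β-keto acid 6 and this loses CO2 through the usual six-membered transition state, leaving the C2 and C4 carbonyls untouched.

Step 4
Reactants: 7 1-methylpyrrolidine-2,4-dione
Product: 8 4-bromo-1-methyl-1,5-dihydro-2H-pyrrol-2-one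
Conditions: (COBr)2 (1.2 equiv), DMF (cat.), CH2Cl2, 0 °C to rt; water quench
Reagents that add atoms: oxalyl bromide, O=C(Br)C(=O)Br
Why: Vilsmeier-type deoxybromination of a cyclic 1,3-dicarbonyl enol, in which the bromoiminium salt formed from (COBr)2 and DMF activates the C4 enol oxygen and bromide then adds to C4 and expels DMF (addition–elimination), as in the conversion of tetronic and tetramic acids to their 4-bromo derivatives, while the less reactive lactam carbonyl stays intact at this temperature.

Step 5
Reactants: 8 4-bromo-1-methyl-1,5-dihydro-2H-pyrrol-2-one
Product: 9 2,4-dibromo-1-methyl-1H-pyrrole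
Conditions: POBr3 (1.5 equiv), ClCH2CH2Cl, 70 °C; poured onto ice, organic layer washed with aq. NaHCO3, short pad of basic alumina; kept cold and dark, used the same day
Reagents that add atoms: phosphorus oxybromide, O=P(Br)(Br)Br
Why: Dehydrative deoxybromination of a lactam with POBr3, in which O-phosphorylation of the C2 carbonyl gives an activated iminium, bromide substitutes at C2 by addition–elimination and loss of a C5 proton aromatises the ring; this is the halo-dehydroxylation that converts pyrrolin-2-ones to 2-halopyrroles under Vilsmeier haloformylation conditions and 2-pyridones to 2-bromopyridines.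

Step 6
Reactants: 9 2,4-dibromo-1-methyl-1H-pyrrole
Product: 10 2,3,4,5-tetrabromo-1-methyl-1H-pyrrole
Conditions: NBS (2.1 equiv), THF, −78 °C to rt, dark
Reagents that add atoms: N-bromosuccinimide, O=C1CCC(=O)N1Br
Why: Electrophilic aromatic bromination of an electron-rich N-alkylpyrrole with NBS, the free α position C5 reacting first and the β position C3 second; these are the only C–H positions left, so the reaction should stop at the perbrominated, deactivated ring.

**Compound list**

1 | sarcosine ethyl ester hydrochloride (ethyl N-methylglycinate hydrochloride) | CNCC(=O)OCC.Cl | starting material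
2 | ethyl malonyl chloride (ethyl 3-chloro-3-oxopropanoate) | CCOC(=O)CC(=O)Cl | starting material
3 | ethyl N-(3-ethoxy-3-oxopropanoyl)-N-methylglycinate | CCOC(=O)CC(=O)N(C)CC(=O)OCC | intermediate
4 | sodium 4-(ethoxycarbonyl)-1-methyl-5-oxo-2,5-dihydro-1H-pyrrol-3-olate (sodium enolate of 5) | CCOC(=O)C1=C([O-])CN(C)C1=O.[Na+] | intermediate (not isolated)
5 | ethyl 4-hydroxy-1-methyl-2-oxo-2,5-dihydro-1H-pyrrole-3-carboxylate | CCOC(=O)C1=C(O)CN(C)C1=O | intermediate
6 | 4-hydroxy-1-methyl-2-oxo-2,5-dihydro-1H-pyrrole-3-carboxylic acid | OC(=O)C1=C(O)CN(C)C1=O | intermediate (not isolated)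
7 | 1-methylpyrrolidine-2,4-dione | CN1CC(=O)CC1=O | intermediate
8 | 4-bromo-1-methyl-1,5-dihydro-2H-pyrrol-2-one | CN1CC(Br)=CC1=O | intermediate
9 | 2,4-dibromo-1-methyl-1H-pyrrole | Cn1cc(Br)cc1Br | intermediate
10 | 2,3,4,5-tetrabromo-1-methyl-1H-pyrrole | Cn1c(Br)c(Br)c(Br)c1Br | target

**Step count**

Total steps: 6. Longest linear sequence: 6 steps (1 or 2 to 10).

**Steps most likely to fail**

1. Step 5 (lactam oxygen to bromine with aromatisation). Three processes could cut the conversion:
   - incomplete exchange at the lactam carbon;
   - Vilsmeier-type self-condensation, in which the pyrrole already formed attacks, through its free C5, the activated lactam of unreacted 8;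
   - acid-promoted oligomerisation of the electron-rich bromopyrrole during the reaction or the quench. Simple migration of bromine around the ring would not matter, because step 6 is exhaustive.

   Fallback, setting out from 8: reduce the lactam carbonyl with i-Bu2AlH in CH2Cl2 at −78 °C to the racemic hemiaminal 4-bromo-1-methyl-2,5-dihydro-1H-pyrrol-2-ol F1. On mildly acidic work-up this should lose water to give 3-bromo-1-methyl-1H-pyrrole F2. Exhaustive bromination of the three free positions with NBS (3 equiv) in THF then returns to the route at 10. In this variant the C2 bromine is introduced by electrophilic substitution instead of oxygen exchange.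

2. Step 3 (loss of the ester). The C3-unsubstituted tetramic acid may self-condense in an aldol sense (C3 of one molecule onto the C4 ketone of another) while it is formed hot or during concentration.

   Fallback, setting out from 5: keep the carboxyl carbon through the aromatisation and remove it last.
   - POBr3 in ClCH2CH2Cl at 80 °C should exchange both ring oxygens of 5 to give ethyl 2,4-dibromo-1-methyl-1H-pyrrole-3-carboxylate F3, a bromopyrrole stabilised by the ester.
   - LiOH in THF/H2O should give 2,4-dibromo-1-methyl-1H-pyrrole-3-carboxylic acid F4.
   - NBS (excess) with NaHCO3 in DMF should brominate C5 to 2,4,5-tribromo-1-methyl-1H-pyrrole-3-carboxylic acid F5 (not isolated) and then replace the carboxyl group at C3 by ipso-bromodecarboxylation, returning to the route at 10.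

3. Step 4 (enol oxygen to bromine at C4). The nucleophilic C3 of the enol may attack the bromoiminium carbon (aminomethylenation or formylation at C3) in competition with O-activation, and the HBr set free may promote self-condensation of 7.

   Fallback, setting out from 7: sulfonylate the enol oxygen with Tf2O and Et3N in CH2Cl2 at −78 °C to give 1-methyl-5-oxo-2,5-dihydro-1H-pyrrol-3-yl trifluoromethanesulfonate F6. No carbon electrophile is present in this step. Displacing the triflate with LiBr in refluxing acetone, by addition–elimination at the β-carbon of the unsaturated lactam, returns to the route at 8.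

**Further compounds**

F1 | step 5 | 4-bromo-1-methyl-2,5-dihydro-1H-pyrrol-2-ol (racemic) | CN1CC(Br)=CC1O
F2 | step 5 | 3-bromo-1-methyl-1H-pyrrole | Cn1ccc(Br)c1
F3 | step 3 | ethyl 2,4-dibromo-1-methyl-1H-pyrrole-3-carboxylate | CCOC(=O)c1c(Br)cn(C)c1Br
F4 | step 3 | 2,4-dibromo-1-methyl-1H-pyrrole-3-carboxylic acid | OC(=O)c1c(Br)cn(C)c1Br
F5 | step 3 | 2,4,5-tribromo-1-methyl-1H-pyrrole-3-carboxylic acid | OC(=O)c1c(Br)c(Br)n(C)c1Br
F6 | step 4 | 1-methyl-5-oxo-2,5-dihydro-1H-pyrrol-3-yl trifluoromethanesulfonate | CN1CC(OS(=O)(=O)C(F)(F)F)=CC1=O
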